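The product comes as two species, D and Q. We want the share of D in their sum, early and late, in the flask charged like Thursday's run, which is that same flask followed through its first days.

in all of them: J 0.30 M; X 0.285 M
- Thursday's: Z 6 mM; the very flask that is asked about, followed so far
- Wednesday's: Z 4 mM; run made earlier
- flask: Z 6.0 mM; time 15 d

| run | time / d | D / % | Q / % | J / % |
|---|---|---|---|---|
| Thursday's | 0.625 | 7.3 | 2.4 | 91.0 |
| Thursday's | 1.25 | 11.3 | 3.6 | 84.3 |
| Thursday's | 1.67 | 13.6 | 6.3 | 81.1 |
| Thursday's | 2.50 | 17.2 | 4.8 | 74.0 |
| Thursday's | 3.00 | 17.8 | 4.2 | 72.9 |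
| Wednesday's | 1.25 | 10.6 | 2.0 | 85.8 |
| Wednesday's | 2.50 | 16.2 | 6.0 | 75.3 |
| Wednesday's | 4.00 | 20.3 | 5.5 | 69.9 |
| Wednesday's | 8.00 | 19.5 | 7.1 | 67.9 |
| Wednesday's | 15.0 | 20.4 | 7.9 | 67.6 |

(standard deviation of a reading: 1 percentage point)

1. share of D in D plus Q at 5.0 h
2. share of D in D plus Q at 15 d

- given per volume of solution although it is solid: J
- the numbers in the tables scatter by 1 percentage point (one standard deviation)
- at the start none of J is in solution

We reckon by hand. One reading says little: Thursday's share is 68.3% at 1.67 d and 80.9% at 3.00 d, because a scatter of 1 percentage point sits on a sum D + Q of about 19.9%. So we add up before we divide. Thursday's readings give 75.9% and Wednesday's 75.3%, with 6 mM of Z against 4 mM, so we read no effect of Z on the split. The two runs can then go together: the summed D over the summed D plus Q of both runs, the pooled selectivity s, is 75.6%. We commit to s at both asked times.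

The weak link is time, since 5.0 h lies before the first reading at 0.625 d. So we cut the pool by time instead. The readings up to 1.25 d give 78.5%, and those from 8.00 d on give 72.7%. The gap of 5.8 points has a scatter of its own, about 4.3 points, so the readings neither show a drift nor exclude one. We keep s, and at 5.0 h it stays an extrapolation.

The forecast parts from us by putting the two times apart: 79% (70% to 90%) at 5.0 h and 73% (65% to 79%) at 15 d, with “no clear dependence on Z”.

The flask gives 77.1% at 5.0 h and 76.2% at 15 d.

    L + X ⇌ D (K = 32.0 /M, k = 0.130 /M/min)
    J ⇌ L, rate k2*(cs2 - [L]) while solid is left; crystals form when [L] > cs2 (solubility = 10.0 mM, k = 0.00370 /min)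
    L + X ⇌ Q (K = 10.0 /M, k = 0.0260 /M/min)
    L ⇌ E (K = 0.440, k = 0.0100 /min)
    D + Z ⇌ Q + Z, rate k5*[Z]*[D] forward; the back reaction follows from the equilibrium constant (k = 0.950 /M/min)

In this flask the forward step from D to Q through Z has a half-life of 0.084 d, short against 15 d, so 15 d holds about 179 such half-lives and 5.0 h about 2.48. Our s lies 0.6 points below the share at 15 d. The neighbour flask, charged with 0.12 M of J, ends with D + Q at 70.2% of its own smaller J charge, and s times that gives 53.1% of that charge as D, where it holds 53.5%.

The earlier runs and the new flask stem from a simulated flask for substances that don't exist; noise was put on by code.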